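**Assumption:** positions carry labdane numbers (C1–C20; ring A = C1–C5 and C10, ring B = C5–C10). The SMILES is read as the (5S,6R,8R,9R,10S) isomer: 6β-OAc, 8α-CH3, 9α-OH, 10β-CH3, 5α-H.

## Retrosynthetic overview

1. The butenolide ring is attached last and preformed: cross-metathesis of a C9 allyl group with α-methylene-γ-butyrolactone, then an exo-to-endo alkene shift. The 6β-OAc comes from a C6 ketone.
2. Ring A is closed by forming C4–C5: a hydrogen-atom-transfer-initiated cation/enol silane cyclisation of a homoprenyl chain on C10.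
3. C10–C1 and C8–CH3 are made by two alkoxide-directed conjugate additions, both delivered on the face of the C9 oxygen.
4. The key disconnection is C9–O: enantioselective para-hydroxylative dearomatisation of 3-methyl-4-allylphenol gives ring B as a p-quinol whose carbinol centre controls every other stereocentre.
5. Ring order: ring B (from the arene), then ring A, then the lactone ring; the arene comes from 4-bromo-3-methylphenol and an allylboronate.

## Route

**Step 1**
Reactants: 1 4-bromo-3-methylphenol; 2 4,4,5,5-tetramethyl-2-(prop-2-en-1-yl)-1,3,2-dioxaborolane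
Product: 3 3-methyl-4-(prop-2-en-1-yl)phenol
Conditions: Pd(dppf)Cl2 (3 mol%), K2CO3, 1,4-dioxane/H2O, 80 °C
Reagents that add atoms: none
Why: Suzuki–Miyaura coupling of the aryl bromide with the allylboronate tolerates the free phenol and installs, para to oxygen, the three-carbon unit that becomes C11–C12 of the side chain; no stereocentre is formed.

**Step 2**
Reactants: 3 3-methyl-4-(prop-2-en-1-yl)phenol
Product: 4 (4R)-4-hydroxy-3-methyl-4-(prop-2-en-1-yl)cyclohexa-2,5-dien-1-one
Conditions: C2-symmetric 2-iodo-1,3-bis{[1-(mesitylamino)-1-oxopropan-2-yl]oxy}benzene (10 mol%; the enantiomer that leads to the 4R quinol is used), mCPBA (1.2 equiv), MeCN/H2O 9:1, −10 °C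
Reagents that add atoms: water, O
Why: Proposed new method: enantioselective para-hydroxylative dearomatisation with water, in which the phenol becomes an aryloxy ligand on the trivalent iodine centre generated from the iodoarene and mCPBA, the two lactamide N–H···O hydrogen bonds fold the side arms into a helical pocket that forces the meta-methyl group away from one mesityl wall and shields one ring face, so that water attacks C4 on the open face as the iodoarene leaves and creates the C9 carbinol stereocentre (R); the closest known reaction type is chiral iodoarene-catalysed oxidative dearomatisation of phenols (Kita spirolactonisation and low-selectivity p-quinol formation), which has not been shown to give high selectivity for an intermolecular hydroxylation that must tell a meta-methyl from a meta-hydrogen.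

**Step 3**
Reactants: 4 (4R)-4-hydroxy-3-methyl-4-(prop-2-en-1-yl)cyclohexa-2,5-dien-1-one
Product: 5 (4R,5R)-4-hydroxy-3,5-dimethyl-4-(prop-2-en-1-yl)cyclohex-2-en-1-one
Conditions: MeMgBr (3.5 equiv), THF/DMPU, −78 → −20 °C; then H2O
Reagents that add atoms: methylmagnesium bromide, C[Mg]Br
Why: Ligand-assisted nucleophilic addition (alkoxide-directed 1,4-addition of a Grignard reagent to a 4-oxido dienone): the magnesium alkoxide binds MeMgBr and hands methyl to the unsubstituted β-carbon (C8) on the oxygen-bearing face, which sets C8 (8R, methyl cis to OH) and leaves the β-methylated enone arm intact.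

**Step 4**
Reactants: 5 (4R,5R)-4-hydroxy-3,5-dimethyl-4-(prop-2-en-1-yl)cyclohex-2-en-1-one; 6 5-bromo-2-methylpent-2-ene
Product: 9 trimethylsilyl enol ether (C1=C2) of (3S,4R,5R)-3,5-dimethyl-3-(4-methylpent-3-en-1-yl)-4-(prop-2-en-1-yl)-4-[(trimethylsilyl)oxy]cyclohexan-1-one, via Grignard reagent 7 (not isolated), via magnesium enolate 8 (not isolated)
Conditions: 6, Mg, THF, rt (gives 7, 3.5 equiv); then 5, THF/DMPU, −78 → 0 °C; then TMSCl, Et3N, −78 °C → rt
Reagents that add atoms: chlorotrimethylsilane, C[Si](C)(C)Cl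
Why: A second alkoxide-directed 1,4-addition, in which the first equivalent of Grignard reagent forms the magnesium alkoxide and the next delivers the homoprenyl chain to the β-methyl carbon (C10) on the oxygen face, creates the C10 quaternary stereocentre with the chain cis to the C9 oxygen (angular methyl β), and O-silylation then fixes the regiodefined C5=C6 enolate and masks the alkoxide.

**Step 5**
Reactants: 9 trimethylsilyl enol ether (C1=C2) of (3S,4R,5R)-3,5-dimethyl-3-(4-methylpent-3-en-1-yl)-4-(prop-2-en-1-yl)-4-[(trimethylsilyl)oxy]cyclohexan-1-one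
Product: 11 (3R,4R,4aS,8aS)-4-hydroxy-3,4a,8,8-tetramethyl-4-(prop-2-en-1-yl)octahydronaphthalen-1(2H)-one, via silyl ether 10 (not isolated)
Conditions: [N,N′-bis(3,5-di-tert-butylsalicylidene)cyclohexane-1,2-diaminato]cobalt, Co(C36H52N2O2) (5 mol%), N-fluoro-2,4,6-trimethylpyridinium tetrafluoroborate (1.2 equiv), PhSiH3 (1.2 equiv), PhCF3, 0 °C; then K2CO3 (0.2 equiv), MeOH, 50 °C
Reagents that add atoms: none
Why: Proposed new method: hydrogen-atom transfer from the cobalt hydride to the trisubstituted alkene gives the tertiary C4 radical, which is oxidised through an alkylcobalt species (formally tetravalent cobalt) to a tertiary cation equivalent under non-acidic conditions that do not ionise the tertiary C9 silyl ether, and the enol silane captures it through a six-membered transition state (Mukaiyama-type C-alkylation) to close ring A and form the gem-dimethyl carbon, after which K2CO3/MeOH removes the silyl ether and equilibrates C5 to the trans ring fusion (5S); the closest known reaction types are cobalt–salen/N-fluoropyridinium/silane radical–polar crossover hydrofunctionalisation with O-, N- and arene nucleophiles and the Reetz tert-alkylation of enol silanes.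

**Step 6**
Reactants: 11 (3R,4R,4aS,8aS)-4-hydroxy-3,4a,8,8-tetramethyl-4-(prop-2-en-1-yl)octahydronaphthalen-1(2H)-one
Product: 12 (1R,3R,4R,4aS,8aS)-3,4a,8,8-tetramethyl-4-(prop-2-en-1-yl)decahydronaphthalene-1,4-diol
Conditions: NaBH4, MeOH, 0 °C
Reagents that add atoms: none
Why: Borohydride reduction of the C6 ketone takes place from the open α-face because the β-face is screened by the syn-axial C10 and C4β methyl groups, which gives the axial 6β-alcohol (6R).

**Step 7**
Reactants: 12 (1R,3R,4R,4aS,8aS)-3,4a,8,8-tetramethyl-4-(prop-2-en-1-yl)decahydronaphthalene-1,4-diol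
Product: 13 (1R,3R,4R,4aS,8aS)-4-hydroxy-3,4a,8,8-tetramethyl-4-(prop-2-en-1-yl)decahydronaphthalen-1-yl acetate
Conditions: Ac2O, DMAP (cat.), pyridine, 50 °C
Reagents that add atoms: acetic anhydride, CC(=O)OC(C)=O
Why: DMAP-catalysed acylation acetylates only the secondary 6β-hydroxyl, since the tertiary C9 hydroxyl flanked by two fully substituted carbons does not react.

**Step 8**
Reactants: 13 (1R,3R,4R,4aS,8aS)-4-hydroxy-3,4a,8,8-tetramethyl-4-(prop-2-en-1-yl)decahydronaphthalen-1-yl acetate; 14 3-methylidenedihydrofuran-2(3H)-one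
Product: 15 (1R,3R,4R,4aS,8aS)-4-hydroxy-3,4a,8,8-tetramethyl-4-[(2E)-2-(2-oxodihydrofuran-3(2H)-ylidene)ethyl]decahydronaphthalen-1-yl acetate
Conditions: 14 (3 equiv), RuCl2(=CH–C6H4-2-OiPr)(H2IMes) (second-generation Hoveyda–Grubbs catalyst; H2IMes = 1,3-dimesitylimidazolidin-2-ylidene, 5 mol%), 2,6-dichloro-1,4-benzoquinone (10 mol%), CH2Cl2, 40 °C
Reagents that add atoms: none
Why: Olefin cross-metathesis of the terminal allyl group with the 1,1-disubstituted methylene lactone forms the C12–C13 alkene as the E-alkylidene lactone with loss of ethene, and the quinone additive suppresses ruthenium hydride isomerisation of the lactone partner.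

**Step 9**
Reactants: 15 (1R,3R,4R,4aS,8aS)-4-hydroxy-3,4a,8,8-tetramethyl-4-[(2E)-2-(2-oxodihydrofuran-3(2H)-ylidene)ethyl]decahydronaphthalen-1-yl acetate
Product: 16 (1R,3R,4R,4aS,8aS)-4-hydroxy-3,4a,8,8-tetramethyl-4-[2-(2-oxo-2,5-dihydrofuran-3-yl)ethyl]decahydronaphthalen-1-yl acetate
Conditions: RhCl3·3H2O (5 mol%), EtOH, 75 °C
Reagents that add atoms: none
Why: Rhodium hydride-mediated exo-to-endo double-bond migration moves the alkene into the lactone ring to give the more stable α-substituted butenolide without touching any stereocentre.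

## Compound list

1 | 4-bromo-3-methylphenol | Cc1cc(O)ccc1Br | starting material
2 | 4,4,5,5-tetramethyl-2-(prop-2-en-1-yl)-1,3,2-dioxaborolane (allylboronic acid pinacol ester) | C=CCB1OC(C)(C)C(C)(C)O1 | starting material
3 | 3-methyl-4-(prop-2-en-1-yl)phenol | C=CCc1ccc(O)cc1C | intermediate
4 | (4R)-4-hydroxy-3-methyl-4-(prop-2-en-1-yl)cyclohexa-2,5-dien-1-one | O=C1C=C[C@](O)(CC=C)C(C)=C1 | intermediate
5 | (4R,5R)-4-hydroxy-3,5-dimethyl-4-(prop-2-en-1-yl)cyclohex-2-en-1-one (5-methyl cis to OH) | O=C1C[C@@H](C)[C@](O)(CC=C)C(C)=C1 | intermediate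
6 | 5-bromo-2-methylpent-2-ene | CC(C)=CCCBr | starting material
7 | (4-methylpent-3-en-1-yl)magnesium bromide | CC(C)=CCC[Mg]Br | intermediate
8 | bis(bromomagnesium) enolate–alkoxide of (3S,4R,5R)-4-hydroxy-3,5-dimethyl-3-(4-methylpent-3-en-1-yl)-4-(prop-2-en-1-yl)cyclohexan-1-one | Br[Mg]OC1C[C@@H](C)[C@](O[Mg]Br)(CC=C)[C@@](C)(CCC=C(C)C)C=1 | intermediate
9 | trimethylsilyl enol ether (C1=C2) of (3S,4R,5R)-3,5-dimethyl-3-(4-methylpent-3-en-1-yl)-4-(prop-2-en-1-yl)-4-[(trimethylsilyl)oxy]cyclohexan-1-one | C[Si](C)(C)OC1C[C@@H](C)[C@](O[Si](C)(C)C)(CC=C)[C@@](C)(CCC=C(C)C)C=1 | intermediate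
10 | (3R,4R,4aS)-3,4a,8,8-tetramethyl-4-(prop-2-en-1-yl)-4-[(trimethylsilyl)oxy]octahydronaphthalen-1(2H)-one, mixture of C8a epimers | O=C1C[C@@H](C)[C@](O[Si](C)(C)C)(CC=C)[C@@]2(C)CCCC(C)(C)C12 | intermediate
11 | (3R,4R,4aS,8aS)-4-hydroxy-3,4a,8,8-tetramethyl-4-(prop-2-en-1-yl)octahydronaphthalen-1(2H)-one (trans-fused) | O=C1C[C@@H](C)[C@](O)(CC=C)[C@@]2(C)CCCC(C)(C)[C@H]12 | intermediate
12 | (1R,3R,4R,4aS,8aS)-3,4a,8,8-tetramethyl-4-(prop-2-en-1-yl)decahydronaphthalene-1,4-diol | O[C@@H]1C[C@@H](C)[C@](O)(CC=C)[C@@]2(C)CCCC(C)(C)[C@H]12 | intermediate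
13 | (1R,3R,4R,4aS,8aS)-4-hydroxy-3,4a,8,8-tetramethyl-4-(prop-2-en-1-yl)decahydronaphthalen-1-yl acetate | CC(=O)O[C@@H]1C[C@@H](C)[C@](O)(CC=C)[C@@]2(C)CCCC(C)(C)[C@H]12 | intermediate
14 | 3-methylidenedihydrofuran-2(3H)-one (α-methylene-γ-butyrolactone) | C=C1CCOC1=O | starting material
15 | (1R,3R,4R,4aS,8aS)-4-hydroxy-3,4a,8,8-tetramethyl-4-[(2E)-2-(2-oxodihydrofuran-3(2H)-ylidene)ethyl]decahydronaphthalen-1-yl acetate | CC(=O)O[C@@H]1C[C@@H](C)[C@](O)(C/C=C3\CCOC3=O)[C@@]2(C)CCCC(C)(C)[C@H]12 | intermediate
16 | (1R,3R,4R,4aS,8aS)-4-hydroxy-3,4a,8,8-tetramethyl-4-[2-(2-oxo-2,5-dihydrofuran-3-yl)ethyl]decahydronaphthalen-1-yl acetate | CC(=O)O[C@@H]1C[C@@H](C)[C@](O)(CCC2=CCOC2=O)[C@@]2(C)CCCC(C)(C)[C@H]12 | target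

## Step count and risks

Total step count: 9. Longest linear sequence: 9 steps (1 → 16).

**Step 2 (proposed new method).** The risk is insufficient enantioselectivity, or competing epoxidation of the allyl group by the peracid. The fallback uses known chemistry and sets out from phenol 3. PhI(OAc)2 in MeCN/H2O at 0 °C (the standard racemic p-quinol synthesis) gives racemic 4-hydroxy-3-methyl-4-(prop-2-en-1-yl)cyclohexa-2,5-dien-1-one F1. Preparative chiral-phase supercritical fluid chromatography separates the enantiomers, and the R enantiomer is compound 4, where the route is rejoined. The absolute configuration then comes from resolution instead of catalysis.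

**Step 4.** The risk is that 1,2-addition or enolisation wins over a 1,4-delivery that must create a quaternary carbon next to a fully substituted carbinol. The fallback moves the chain onto the arene and brings in the angular methyl with a small cuprate instead; it sets out from boronate 2.
- Suzuki coupling as in step 1 with 4-bromo-3-chlorophenol F2 gives 3-chloro-4-(prop-2-en-1-yl)phenol F3.
- Kumada coupling with Grignard reagent 7 (Ni(dppp)Cl2, THF, 50 °C) gives 3-(4-methylpent-3-en-1-yl)-4-(prop-2-en-1-yl)phenol F4.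
- Dearomatisation as in step 2, but with the preformed diacetoxy-λ3-iodane of the same iodoarene (of the appropriate handedness for F5) in place of the peracid to spare the trisubstituted alkene, gives (4R)-4-hydroxy-3-(4-methylpent-3-en-1-yl)-4-(prop-2-en-1-yl)cyclohexa-2,5-dien-1-one F5.
- MeMgBr as in step 3 gives (4R,5R)-4-hydroxy-5-methyl-3-(4-methylpent-3-en-1-yl)-4-(prop-2-en-1-yl)cyclohex-2-en-1-one F6.
- Me2CuLi, TMSCl, Et3N, THF, −78 °C adds the C10 methyl by ordinary cuprate 1,4-addition anti to the C9 oxygen and silylates enolate and alkoxide. This gives compound 9, where the route is rejoined.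

**Step 5 (proposed new method).** The risks are that the enol silane has not been shown to capture a cation made this way, and that hydrogen-atom transfer to the enol silane or the allyl group, or fluorination of the enol silane by the oxidant, competes. The fallback uses known chemistry and sets out from bromide 6 and enone 5.
- HCl (g), CH2Cl2, 0 °C converts 6 into 1-bromo-4-chloro-4-methylpentane F7.
- Activated Mg (Rieke), THF, −78 °C inserts only into the C–Br bond and gives (4-chloro-4-methylpentyl)magnesium bromide F8.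
- Directed addition to 5 and TMSCl trapping as in step 4 gives the trimethylsilyl enol ether (C1=C2) of (3S,4R,5R)-3-(4-chloro-4-methylpentyl)-3,5-dimethyl-4-(prop-2-en-1-yl)-4-[(trimethylsilyl)oxy]cyclohexan-1-one F9.
- TiCl4, CH2Cl2, −78 °C ionises the tertiary chloride and the enol silane is alkylated intramolecularly (Reetz tert-alkylation). This gives silyl ether 10, where the route is rejoined before the K2CO3/MeOH treatment of step 5.

## Further compounds

F1 | step 2 | racemic 4-hydroxy-3-methyl-4-(prop-2-en-1-yl)cyclohexa-2,5-dien-1-one | O=C1C=CC(O)(CC=C)C(C)=C1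
F2 | step 4 | 4-bromo-3-chlorophenol | Oc1ccc(Br)c(Cl)c1
F3 | step 4 | 3-chloro-4-(prop-2-en-1-yl)phenol | C=CCc1ccc(O)cc1Cl
F4 | step 4 | 3-(4-methylpent-3-en-1-yl)-4-(prop-2-en-1-yl)phenol | C=CCc1ccc(O)cc1CCC=C(C)C
F5 | step 4 | (4R)-4-hydroxy-3-(4-methylpent-3-en-1-yl)-4-(prop-2-en-1-yl)cyclohexa-2,5-dien-1-one | O=C1C=C[C@](O)(CC=C)C(CCC=C(C)C)=C1
F6 | step 4 | (4R,5R)-4-hydroxy-5-methyl-3-(4-methylpent-3-en-1-yl)-4-(prop-2-en-1-yl)cyclohex-2-en-1-one | O=C1C[C@@H](C)[C@](O)(CC=C)C(CCC=C(C)C)=C1
F7 | step 5 | 1-bromo-4-chloro-4-methylpentane | CC(C)(Cl)CCCBr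
F8 | step 5 | (4-chloro-4-methylpentyl)magnesium bromide | CC(C)(Cl)CCC[Mg]Br
F9 | step 5 | trimethylsilyl enol ether (C1=C2) of (3S,4R,5R)-3-(4-chloro-4-methylpentyl)-3,5-dimethyl-4-(prop-2-en-1-yl)-4-[(trimethylsilyl)oxy]cyclohexan-1-one | C[Si](C)(C)OC1C[C@@H](C)[C@](O[Si](C)(C)C)(CC=C)[C@@](C)(CCCC(C)(C)Cl)C=1
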